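Rings: A = biaryl ring with OH para to the axis; B = 4-hydroxy-3-aryloxy ring; C = para-phenylene; D = biaryl ring with OH ortho to the axis. Cuts, in order: two O–CH3 bonds; one benzylic C–H next to ring A (traced back to a C–O bond to the ring D oxygen) together with the C–D ethano bridge (traced back to C=C); the A–D biaryl bond; the O–CH ether bond; the B–CH2 bond; the B–O–C diaryl ether bond.
Enabling feature: the phenol oxygen of ring D and the benzylic CH2 next to ring A both sit ortho to the biaryl bond, so O, two carbons of ring D, two carbons of ring A and that CH2 carbon form a six-atom loop. Joining O to the benzylic carbon first (an aryl benzyl ether) leaves the biaryl bond as the last side of a six-membered pyran ring; both bridge atoms are native, so hydrogenolysis of the benzylic C–O bond later returns CH2 and OH with nothing left to remove.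
Forward: the chain is joined B–O–C, then A–CO–CH2–B, then ring D through the ether oxygen (steps 1 to 4). The pyran ring and the biaryl bond arise together by C–H arylation from a bromine placed between O and CHO on ring D (step 5). The 16-membered ring closes as a stilbene (step 6), one hydrogenation saturates it and opens the pyran ring (step 7), and demethylation ends the route (step 8).
The biaryl bond is made before ring C is tied to ring D, because a CH2CH2-linked ring C would offer the same palladium centre a second six-membered closure (to a 9,10-dihydrophenanthrene). The rigid bridge then holds the side chain over the biaryl for the macrocyclisation.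
Stereochemistry: the target has no stereocentre and no assigned axis. The one temporary benzylic stereocentre is carried as a racemate from step 3 and erased in step 7, as is the alkene geometry from step 6.

Key step: step 5

Assumption: the biaryl axis of the target is taken as drawn, without a fixed sense, and every intermediate with the benzylic stereocentre (6, 7 and 9 to 13) is racemic.

Step 1
Reactants: 1 5-bromo-2-methoxyphenol; 2 4-fluorobenzonitrile
Product: 3 4-(5-bromo-2-methoxyphenoxy)benzonitrile
Conditions: K2CO3, DMF, 120 °C
Reagents that add atoms: none
Why: Nucleophilic aromatic substitution (addition–elimination) in which the phenoxide of 1 displaces fluoride para to the nitrile, the future ring C aldehyde, while the unactivated aryl bromide is kept for step 2.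

Step 2
Reactants: 3 4-(5-bromo-2-methoxyphenoxy)benzonitrile; 4 1-(3-methoxyphenyl)ethan-1-one
Product: 5 4-{2-methoxy-5-[2-(3-methoxyphenyl)-2-oxoethyl]phenoxy}benzonitrile
Conditions: Pd2(dba)3 (cat.), Xantphos (cat.), K3PO4, toluene, 90 °C
Reagents that add atoms: none
Why: Palladium-catalysed α-arylation of a methyl ketone enolate with an aryl bromide (Buchwald–Hartwig type) joins ring B to the CH2 of the future A–B bridge; the mild phosphate base spares the nitrile and the more hindered product enolate should resist a second arylation.

Step 3
Reactants: 5 4-{2-methoxy-5-[2-(3-methoxyphenyl)-2-oxoethyl]phenoxy}benzonitrile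
Product: 7 rac-4-{5-[2-hydroxy-2-(3-methoxyphenyl)ethyl]-2-methoxyphenoxy}benzaldehyde, via hydroxy aldimine 6 (not isolated)
Conditions: i-Bu2AlH (3 equiv), CH2Cl2, −78 to 0 °C; then 1 M HCl (aq), rt
Reagents that add atoms: water, O
Why: i-Bu2AlH reduces the ketone to the secondary alkoxide and adds once to the nitrile, the N-aluminated aldimine resisting further hydride until aqueous acid hydrolyses it to the aldehyde (partial reduction of a nitrile); the new benzylic stereocentre is formed without control because step 7 removes it.

Step 4
Reactants: 7 rac-4-{5-[2-hydroxy-2-(3-methoxyphenyl)ethyl]-2-methoxyphenoxy}benzaldehyde; 8 2-bromo-3-hydroxybenzaldehyde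
Product: 9 rac-2-bromo-3-{2-[3-(4-formylphenoxy)-4-methoxyphenyl]-1-(3-methoxyphenyl)ethoxy}benzaldehyde
Conditions: PPh3, DIAD, THF, 0 °C to rt
Reagents that add atoms: none
Why: Mitsunobu etherification in which the acidic phenol 8 displaces the benzylic oxyphosphonium ion with inversion (immaterial for a racemate), tying the ring D oxygen to the benzylic carbon next to ring A and bringing in the bromine, flanked by O and CHO, that marks the coupling carbon of ring D; aldehydes are inert to the reagents.

Step 5
Reactants: 9 rac-2-bromo-3-{2-[3-(4-formylphenoxy)-4-methoxyphenyl]-1-(3-methoxyphenyl)ethoxy}benzaldehyde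
Product: 10 rac-6-[3-(4-formylphenoxy)-4-methoxybenzyl]-8-methoxy-6H-benzo[c]chromene-1-carbaldehyde
Conditions: Pd(OAc)2 (cat.), PCy3·HBF4 (cat.), t-BuCO2H (cat.), K2CO3, DMA, 130 °C
Reagents that add atoms: none
Why: Zerovalent palladium (from Pd(OAc)2 and PCy3) adds oxidatively to the C–Br bond of ring D, which the ortho formyl group activates, pivalate replaces bromide on divalent palladium, and concerted metalation–deprotonation of an ortho C–H of ring A gives a seven-membered diarylpalladacycle (Pd, two carbons of ring D, O, the benzylic CH, two carbons of ring A) that reductively eliminates the biaryl bond. The closest known reaction type is the palladium-catalysed intramolecular direct arylation of 2-bromophenyl benzyl ethers to 6H-benzo[c]chromenes, which is also used for bridged, hindered biaryls. One ring closes, the six-membered pyran ring of the 6H-benzo[c]chromene, by formation of its aryl–aryl side through contraction of the seven-membered palladacycle, the other five ring bonds being already present in 9. No stereocentre is created: the benzylic centre from step 3 stays racemic, the helical twist of the bridged biaryl simply follows it, and neither survives into the target. The step needs site selection on both rings: on ring D the bromine bought with phenol 8 defines the doubly flanked carbon that no C–H activation would choose, and on ring A the tether reaches only the two carbons ortho to the benzylic carbon, of which the one para to OMe is free whereas the one between OMe and the side chain would give a tetra-ortho-substituted bay; closure onto ring B would need an eight-membered palladacycle and should be slower. Reduction of the C–Br bond is held back because the carboxylate-assisted C–H cleavage takes place right next to palladium.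

Step 6
Reactants: 10 rac-6-[3-(4-formylphenoxy)-4-methoxybenzyl]-8-methoxy-6H-benzo[c]chromene-1-carbaldehyde
Product: 12 bridged (Z)-stilbene macrocycle, via titanium pinacolate 11 (not isolated)
Conditions: TiCl4, Zn, pyridine, THF, reflux; 10 added by syringe pump (high dilution)
Reagents that add atoms: none
Why: McMurry reductive coupling of the two aryl aldehydes on low-valent titanium, by way of the titanium pinacolate and its deoxygenation, closes the 16-membered ring; the pyran bridge holds the benzylic side chain pseudo-axial over the biaryl so that the two formyl groups can meet, and either alkene geometry serves.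

Step 7
Reactants: 12 bridged (Z)-stilbene macrocycle
Product: 14 di-O-methyl derivative of the target, via bridged bibenzyl 13 (not isolated)
Conditions: H2 (4 atm), Pd(OH)2/C, EtOAc–AcOH, 50 °C
Reagents that add atoms: none
Why: Catalytic hydrogenation saturates the strained stilbene, and on the same catalyst the aryl benzyl ether bond of the bridge undergoes hydrogenolysis (the reaction type of O-benzyl phenol deprotection), helped by the twist of the bay-substituted biaryl and by release of strain; the bridge atoms become the native ArCH2 and the ring D phenol, and the only stereocentre disappears.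

Step 8
Reactants: 14 di-O-methyl derivative of the target
Product: 15 target
Conditions: BBr3, CH2Cl2, −78 °C to rt; then H2O
Reagents that add atoms: none
Why: BBr3 cleaves both aryl methyl ethers (bromide attack on the methyl group of the boron-complexed ether, then hydrolysis of the aryl borates), the usual last step for bis(bibenzyl)s; the diaryl ether, the biaryl and the ethano bridges are inert.

Compound list
1 | 5-bromo-2-methoxyphenol | COc1ccc(Br)cc1O | starting material
2 | 4-fluorobenzonitrile | N#Cc1ccc(F)cc1 | starting material
3 | 4-(5-bromo-2-methoxyphenoxy)benzonitrile | COc1ccc(Br)cc1Oc1ccc(C#N)cc1 | intermediate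
4 | 1-(3-methoxyphenyl)ethan-1-one (3'-methoxyacetophenone) | CC(=O)c1cccc(OC)c1 | starting material
5 | 4-{2-methoxy-5-[2-(3-methoxyphenyl)-2-oxoethyl]phenoxy}benzonitrile | COc1cccc(c1)C(=O)Cc1ccc(OC)c(c1)Oc1ccc(C#N)cc1 | intermediate
6 | hydroxy aldimine: compound 7 with CH=NH in place of CHO, racemic, present in the flask as its aluminium derivative and drawn metal-free | COc1cccc(c1)C(O)Cc1ccc(OC)c(c1)Oc1ccc(C=N)cc1 | intermediate
7 | rac-4-{5-[2-hydroxy-2-(3-methoxyphenyl)ethyl]-2-methoxyphenoxy}benzaldehyde | COc1cccc(c1)C(O)Cc1ccc(OC)c(c1)Oc1ccc(C=O)cc1 | intermediate
8 | 2-bromo-3-hydroxybenzaldehyde | O=Cc1cccc(O)c1Br | starting material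
9 | rac-2-bromo-3-{2-[3-(4-formylphenoxy)-4-methoxyphenyl]-1-(3-methoxyphenyl)ethoxy}benzaldehyde | COc1cccc(c1)C(Oc1cccc(C=O)c1Br)Cc1ccc(OC)c(c1)Oc1ccc(C=O)cc1 | intermediate
10 | rac-6-[3-(4-formylphenoxy)-4-methoxybenzyl]-8-methoxy-6H-benzo[c]chromene-1-carbaldehyde | COc1ccc2c(c1)C(Cc1ccc(OC)c(c1)Oc1ccc(C=O)cc1)Oc1cccc(C=O)c1-2 | intermediate
11 | macrocyclic pinacol: the two former formyl carbons of 10 joined as CH(OH)–CH(OH), held on titanium as the diolate and drawn metal-free (racemic, mixture at the diol carbons) | COc1ccc2c(c1)C1Cc3ccc(OC)c(c3)Oc3ccc(cc3)C(O)C(O)c3cccc(O1)c3-2 | intermediate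
12 | bridged (Z)-stilbene macrocycle: 16-membered ring with cis CH=CH between ring C and C-1 of the 6H-benzo[c]chromene, pyran bridge kept, OMe on rings A and B (racemic at C-6) | COc1ccc2c(c1)C1Cc3ccc(OC)c(c3)Oc3ccc(cc3)/C=C\c3cccc(O1)c3-2 | intermediate
13 | bridged bibenzyl macrocycle: as 12 with CH2CH2 in place of CH=CH (racemic) | COc1ccc2c(c1)C1Cc3ccc(OC)c(c3)Oc3ccc(cc3)CCc3cccc(O1)c3-2 | intermediate
14 | di-O-methyl derivative of the target (OMe on rings A and B, free OH on ring D) | COc1ccc2c(c1)CCc1ccc(OC)c(c1)Oc1ccc(cc1)CCc1cccc(O)c1-2 | intermediate
15 | target | Oc1ccc2c(c1)CCc1ccc(O)c(c1)Oc1ccc(cc1)CCc1cccc(O)c1-2 | target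

Total step count: 8. Longest linear sequence: 8 steps (1 to 15); 2, 4 and 8 are purchased and enter directly.

Steps most likely to fail

Step 6. The formyl group on ring D lies in the hindered bay and the ring being formed is strained, so the coupling may turn intermolecular (oligomers) or stop at the pinacol stage, and the titanium reagent may reductively cleave the benzylic ether. The fallback sets out from 10 and returns at 12. Both formyl groups are methylenated with Ph3P=CH2 (from Ph3PCH3Br and KOt-Bu, THF, 0 °C) to give the bis-styrene F1. F1 is closed by ring-closing olefin metathesis (second-generation Grubbs catalyst, toluene, 80 °C, high dilution, ethene purged) to 12. A catalytic, non-reducing ring closure thus replaces the stoichiometric low-valent metal.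

Step 7. Saturation of the alkene should be fast, but the C–O hydrogenolysis may stop at 13, because the pyran ring holds the benzylic C–O bond nearer the plane of ring A than in an open benzyl ether, which weakens the overlap the cleavage needs. Forcing conditions could then begin to reduce arene rings. The fallback sets out from 12 and returns at 14. 12 is reduced with diimide (TsNHNH2, NaOAc, DME–H2O, reflux) to 13, which is isolated. The bridge is then opened by electron transfer in solution: lithium 4,4'-di-tert-butylbiphenylide in THF at −78 °C, added until its colour persists, then MeOH. The biaryl accepts the electron, the radical anion expels the ring D phenoxide, and the benzylic anion is protonated to give 14 after acidic work-up. No new compound arises.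

Step 5. The free formyl groups may be attacked at 130 °C (migration of palladium from the ring D carbon to the neighbouring formyl C–H followed by decarbonylation, or base-induced disproportionation), and the C–Br bond may be reduced in competition with the C–H cleavage. The fallback sets out from 9 and returns at 10. Both aldehydes are masked as dimethyl acetals (HC(OMe)3, TsOH cat., MeOH, rt) to give the bis(dimethyl acetal) F2. The same palladium-catalysed closure on F2 gives the bridged bis(dimethyl acetal) F3, which has no acyl C–H beside the metal and no base-sensitive carbonyl. 1 M HCl in THF then returns 10.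

Further compounds
F1 | step 6 | rac-6-[4-methoxy-3-(4-vinylphenoxy)benzyl]-8-methoxy-1-vinyl-6H-benzo[c]chromene (bis-styrene) | COc1ccc2c(c1)C(Cc1ccc(OC)c(c1)Oc1ccc(C=C)cc1)Oc1cccc(C=C)c1-2
F0 | step 7 | none | none
F2 | step 5 | bis(dimethyl acetal) of 9 (racemic) | COc1cccc(c1)C(Oc1cccc(C(OC)OC)c1Br)Cc1ccc(OC)c(c1)Oc1ccc(C(OC)OC)cc1
F3 | step 5 | bis(dimethyl acetal) of 10 (racemic) | COc1ccc2c(c1)C(Cc1ccc(OC)c(c1)Oc1ccc(C(OC)OC)cc1)Oc1cccc(C(OC)OC)c1-2
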